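The cyclohexane ring is opened at the C4–C5 bond, the bond between the two carbinol carbons that carry the p-coumaroyl esters. In the precursor both are aldehyde carbons of like polarity on a 1,3-dioxane, and a trans-selective reductive pinacol coupling with trivalent titanium joins them: one operation closes the carbocycle and sets both C4 and C5. The step exploits the cis relationship of the C1 and C3 oxygens, which are tied as a methylene acetal, so that the ring closure builds a 2,4-dioxabicyclo[3.3.1]nonane in which only the wanted trans diol is diequatorial. The liberated 4,5-diol is acylated, and one Lewis-acid step removes all protecting groups.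

Key step: step 7

Remark: compounds 5, 6 and 8 are carried as mixtures of epimers at the ester-bearing carbon, because step 5 erases that centre; 2 is used as the freshly distilled monomer; C1–C6 in the Why lines are the quinic acid locants.

Step 1
Reactants: 1 pent-3-yn-2-one; 2 tert-butyl glyoxylate
Product: 4 tert-butyl 2-hydroxy-4-oxohept-5-ynoate, via lithium enolate 3 (not isolated)
Conditions: LiN(SiMe3)2, THF, −78 °C; then 2; AcOH, −78 °C
Reagents that add atoms: none
Why: Crossed aldol addition of the kinetic methyl-ketone enolate to the non-enolizable, highly electrophilic aldehyde of the glyoxylate should give the C1–C2 bond; the new carbinol centre is racemic, which does not matter because it is erased in step 5, and the cold acidic quench avoids cyclization of the β-hydroxy ynone.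

Step 2
Reactants: 4 tert-butyl 2-hydroxy-4-oxohept-5-ynoate
Product: 5 tert-butyl (4R)-2,4-dihydroxyhept-5-ynoate
Conditions: Ru(p-cymene)[(R,R)-TsNCH(Ph)CH(Ph)NH] (1 mol %), iPrOH, 23 °C
Reagents that add atoms: none
Why: Asymmetric transfer hydrogenation of an alkynyl ketone (Noyori type) under base-free conditions should set the (4R) carbinol (C3) by catalyst control, the (R,R) catalyst being the enantiomer that gives (R)-alkynyl carbinols, while the neutral medium spares the β-hydroxy ketone and the tert-butyl ester.

Step 3
Reactants: 5 tert-butyl (4R)-2,4-dihydroxyhept-5-ynoate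
Product: 6 tert-butyl (4R,5Z)-2,4-dihydroxyhept-5-enoate
Conditions: H2 (1 atm), Pd/CaCO3 poisoned with Pb(OAc)2, quinoline, EtOAc, 23 °C
Reagents that add atoms: none
Why: Lindlar semihydrogenation adds hydrogen syn to the alkyne and should stop at the (Z)-alkene, which serves as the masked C4 aldehyde; the neutral conditions keep the γ-hydroxy tert-butyl ester from lactonizing.

Step 4
Reactants: 6 tert-butyl (4R,5Z)-2,4-dihydroxyhept-5-enoate; 7 dimethoxymethane
Product: 8 tert-butyl (6R)-6-[(1Z)-prop-1-en-1-yl]-1,3-dioxane-4-carboxylate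
Conditions: CH2(OMe)2 (solvent), LiBr, TsOH·H2O (cat.), 23 °C
Reagents that add atoms: dimethoxymethane (7), COCOC
Why: Acid-catalysed transacetalization of the 1,3-diol with a large excess of the formaldehyde acetal should close the six-membered formal faster than the hindered tert-butyl ester can lactonize, and it installs the tether between the C1 and C3 oxygens.

Step 5
Reactants: 8 tert-butyl (6R)-6-[(1Z)-prop-1-en-1-yl]-1,3-dioxane-4-carboxylate; 9 allyl bromide
Product: 11 tert-butyl (4R,6R)-4-(prop-2-en-1-yl)-6-[(1Z)-prop-1-en-1-yl]-1,3-dioxane-4-carboxylate, via lithium ester enolate 10 (not isolated)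
Conditions: LiN(iPr)2, THF, −78 °C; then allyl bromide, DMPU, −78 to −40 °C
Reagents that add atoms: allyl bromide (9), C=CCBr
Why: Alkylation of the exocyclic ester enolate of a 1,3-dioxane, in which the equatorial propenyl group anchors the chair and the syn-axial hydrogens at C2 and C6 of the dioxane shield the axial face, should bring the allyl group in equatorially, cis to the propenyl group, so that both epimers of 8 converge on one quaternary centre (C1).

Step 6
Reactants: 11 tert-butyl (4R,6R)-4-(prop-2-en-1-yl)-6-[(1Z)-prop-1-en-1-yl]-1,3-dioxane-4-carboxylate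
Product: 13 tert-butyl (4S,6R)-6-formyl-4-(2-oxoethyl)-1,3-dioxane-4-carboxylate, via bis-ozonide 12 (not isolated)
Conditions: O3, CH2Cl2, −78 °C; then PPh3, −78 to 23 °C
Reagents that add atoms: ozone, [O-][O+]=O
Why: Ozonolysis with reductive work-up should cleave both alkenes in one operation to the two aldehydes (C4 and C5) without touching a stereocentre; the crude dialdehyde is freed from volatile aldehydes and used at once, because the α-alkoxy aldehyde can epimerize.

Step 7
Reactants: 13 tert-butyl (4S,6R)-6-formyl-4-(2-oxoethyl)-1,3-dioxane-4-carboxylate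
Product: 15 tert-butyl (1R,5R,6S,7R)-6,7-dihydroxy-2,4-dioxabicyclo[3.3.1]nonane-1-carboxylate, via bis(titanoxy) diolate 14 (not isolated)
Conditions: Cp2TiCl2, iPrMgCl, THF, 23 °C; PhMgBr, −78 °C; 13 added slowly (high dilution), −78 to 0 °C; aq. NH4Cl
Reagents that add atoms: none
Why: This is a reductive pinacol coupling of a dialdehyde, a known reaction type (titanium-mediated cyclization of dials to trans-1,2-diols): Cp2TiPh, a trivalent titanium complex, transfers one electron to the chelating α-alkoxy aldehyde, the titanoxy ketyl radical adds to the second, titanium-bound aldehyde, and a second electron transfer gives diolate 14, which the aqueous work-up hydrolyses. The carbocycle closes in the 6-exo-trig mode (ketyl carbon onto the C=O of the 2-oxoethyl arm), which turns the 1,3-dioxane into the 2,4-dioxabicyclo[3.3.1]nonane. The new centre at C7 (C5 of the quinate) is controlled by the dioxane bridge, which blocks the endo face, so the oxygen must sit exo and equatorial. The new centre at C6 (C4 of the quinate) is controlled by the two bulky Cp2(Ph)Ti–O groups, which avoid each other and the axial positions, so the diol should be trans-diequatorial with the C6 oxygen cis to the bridge oxygen at C5. The step needs cyclization over oligomerization and one of four diastereomers; the cis arrangement of the two aldehyde arms from step 5, slow addition at high dilution, and the formal tether that holds the two older oxygens diaxial secure both. The tert-butyl ester and the formal should be inert to the reagent at −78 °C.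

Step 8
Reactants: 15 tert-butyl (1R,5R,6S,7R)-6,7-dihydroxy-2,4-dioxabicyclo[3.3.1]nonane-1-carboxylate; 16 (2E)-3-[4-(benzyloxy)phenyl]prop-2-enoic acid
Product: 17 tert-butyl (1S,5R,6R,7R)-6,7-bis({(2E)-3-[4-(benzyloxy)phenyl]prop-2-enoyl}oxy)-2,4-dioxabicyclo[3.3.1]nonane-1-carboxylate
Conditions: 16 (3 equiv), EDC·HCl, DMAP, CH2Cl2, 23 °C
Reagents that add atoms: (2E)-3-[4-(benzyloxy)phenyl]prop-2-enoic acid (16), OC(=O)/C=C/c1ccc(OCc2ccccc2)cc1
Why: Steglich esterification should acylate the only two free hydroxyls, both equatorial and secondary, while the tether keeps the C1 and C3 oxygens masked, so the 4,5-diester pattern follows without any regiochemical choice.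

Step 9
Reactants: 17 tert-butyl (1S,5R,6R,7R)-6,7-bis({(2E)-3-[4-(benzyloxy)phenyl]prop-2-enoyl}oxy)-2,4-dioxabicyclo[3.3.1]nonane-1-carboxylate
Product: 18 target
Conditions: BCl3, C6HMe5, CH2Cl2, −78 to 0 °C; then MeOH/H2O
Reagents that add atoms: none
Why: Lewis-acid dealkylation with BCl3 should cleave the aryl benzyl ethers (benzyl cation trapped by pentamethylbenzene), the tert-butyl ester (alkyl–oxygen cleavage) and the methylene acetal (through a chloromethyl ether that the work-up hydrolyses), while the cinnamate esters on secondary carbons survive and the absence of base avoids acyl migration.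

Compound list
1 | pent-3-yn-2-one | CC#CC(C)=O | starting material
2 | tert-butyl glyoxylate | O=CC(=O)OC(C)(C)C | starting material
3 | lithium enolate of pent-3-yn-2-one | [Li]OC(=C)C#CC | intermediate
4 | tert-butyl 2-hydroxy-4-oxohept-5-ynoate (racemic) | CC#CC(=O)CC(O)C(=O)OC(C)(C)C | intermediate
5 | tert-butyl (4R)-2,4-dihydroxyhept-5-ynoate (both C2 epimers) | CC#C[C@H](O)CC(O)C(=O)OC(C)(C)C | intermediate
6 | tert-butyl (4R,5Z)-2,4-dihydroxyhept-5-enoate (both C2 epimers) | C/C=C\[C@H](O)CC(O)C(=O)OC(C)(C)C | intermediate
7 | dimethoxymethane | COCOC | starting material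
8 | tert-butyl (6R)-6-[(1Z)-prop-1-en-1-yl]-1,3-dioxane-4-carboxylate (both C4 epimers) | C/C=C\[C@H]1CC(C(=O)OC(C)(C)C)OCO1 | intermediate
9 | allyl bromide | C=CCBr | starting material
10 | lithium ester enolate of 8 | C/C=C\[C@H]1CC(=C(O[Li])OC(C)(C)C)OCO1 | intermediate
11 | tert-butyl (4R,6R)-4-(prop-2-en-1-yl)-6-[(1Z)-prop-1-en-1-yl]-1,3-dioxane-4-carboxylate (allyl cis to propenyl) | C=CC[C@]1(C(=O)OC(C)(C)C)C[C@H](/C=C\C)OCO1 | intermediate
12 | tert-butyl (4S,6R)-6-(5-methyl-1,2,4-trioxolan-3-yl)-4-(1,2,4-trioxolan-3-ylmethyl)-1,3-dioxane-4-carboxylate (bis-ozonide, mixture at the trioxolane carbons) | C1OOC(O1)C[C@]2(C(=O)OC(C)(C)C)C[C@H](C3OC(C)OO3)OCO2 | intermediate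
13 | tert-butyl (4S,6R)-6-formyl-4-(2-oxoethyl)-1,3-dioxane-4-carboxylate | O=CC[C@]1(C(=O)OC(C)(C)C)C[C@H](C=O)OCO1 | intermediate
14 | bis[Cp2(Ph)Ti] diolate of 15 (tetravalent titanium on each oxygen) | C1=CC(C=C1)[Ti](C1C=CC=C1)(c1ccccc1)O[C@@H]1[C@H]2C[C@@](C(=O)OC(C)(C)C)(C[C@H]1O[Ti](C1C=CC=C1)(C1C=CC=C1)c1ccccc1)OCO2 | intermediate
15 | tert-butyl (1R,5R,6S,7R)-6,7-dihydroxy-2,4-dioxabicyclo[3.3.1]nonane-1-carboxylate (both hydroxyls equatorial, trans) | O[C@@H]1[C@H]2C[C@@](C(=O)OC(C)(C)C)(C[C@H]1O)OCO2 | intermediate
16 | (2E)-3-[4-(benzyloxy)phenyl]prop-2-enoic acid | OC(=O)/C=C/c1ccc(OCc2ccccc2)cc1 | starting material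
17 | tert-butyl (1S,5R,6R,7R)-6,7-bis({(2E)-3-[4-(benzyloxy)phenyl]prop-2-enoyl}oxy)-2,4-dioxabicyclo[3.3.1]nonane-1-carboxylate | O=C(/C=C/c1ccc(OCc2ccccc2)cc1)O[C@@H]1[C@H]2C[C@@](C(=O)OC(C)(C)C)(C[C@H]1OC(=O)/C=C/c1ccc(OCc3ccccc3)cc1)OCO2 | intermediate
18 | (1S,3R,4R,5R)-1,3-dihydroxy-4,5-bis{[(2E)-3-(4-hydroxyphenyl)prop-2-enoyl]oxy}cyclohexane-1-carboxylic acid | O=C(/C=C/c1ccc(O)cc1)O[C@@H]1[C@H](O)C[C@@](O)(C(=O)O)C[C@H]1OC(=O)/C=C/c1ccc(O)cc1 | target

Total step count: 9. Longest linear sequence: 9 steps (1 and 2 to 18).

Steps most likely to fail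

Step 7. The trivalent titanium reagent may be too slow with the aliphatic aldehydes, so that simple reduction or oligomerization competes, or facial selectivity at C6 may be poor and give the cis diol. Fallback: from 13, SmI2 in THF/tBuOH at −78 °C (chelation-controlled, cis-selective pinacol cyclization) should give cis diol F1, in which the C7 hydroxyl is still exo and equatorial but the C6 hydroxyl is axial. Steglich esterification with one equivalent of 16 at low temperature should acylate the more accessible equatorial C7 hydroxyl to give monoester F2. A Mitsunobu reaction (PPh3, diisopropyl azodicarboxylate, 16) then esterifies C6 with inversion and comes back to the route at 17.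

Step 5. Facial selectivity in the alkylation of the ester enolate may be poor, because only axial hydrogens shield the axial face; the wrong C4 epimer cannot cyclize in step 7. Fallback: from 6, 2,2-dimethoxypropane and pyridinium p-toluenesulfonate should give acetonide F3, whose axial methyl group blocks the axial face of the enolate carbon. LiN(iPr)2 and allyl bromide then give allylated acetonide F4, aqueous acetic acid removes the acetonide to give diol F5, and the conditions of step 4 convert F5 into 11.

Step 9. The bridged formal may be cleaved incompletely, or a coumaroyl group may be lost or may migrate while three kinds of protecting group fall in one pot. Fallback: from 17, TMSOTf and 2,2'-bipyridyl in CH2Cl2 at 0 °C followed by water should cleave the formal through a pyridinium-type intermediate and the tert-butyl ester through its silyl ester, giving acid F6 with the benzyl ethers intact. BCl3 and pentamethylbenzene at −78 °C then remove only the two aryl benzyl ethers and give 18.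

Further compounds
F1 | step 7 | tert-butyl (1R,5R,6R,7R)-6,7-dihydroxy-2,4-dioxabicyclo[3.3.1]nonane-1-carboxylate (cis diol, C6 hydroxyl axial) | O[C@H]1[C@H]2C[C@@](C(=O)OC(C)(C)C)(C[C@H]1O)OCO2
F2 | step 7 | tert-butyl (1S,5R,6S,7R)-7-({(2E)-3-[4-(benzyloxy)phenyl]prop-2-enoyl}oxy)-6-hydroxy-2,4-dioxabicyclo[3.3.1]nonane-1-carboxylate | O[C@H]1[C@H]2C[C@@](C(=O)OC(C)(C)C)(C[C@H]1OC(=O)/C=C/c1ccc(OCc3ccccc3)cc1)OCO2
F3 | step 5 | tert-butyl (6R)-2,2-dimethyl-6-[(1Z)-prop-1-en-1-yl]-1,3-dioxane-4-carboxylate | C/C=C\[C@H]1CC(C(=O)OC(C)(C)C)OC(C)(C)O1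
F4 | step 5 | tert-butyl (4R,6R)-2,2-dimethyl-4-(prop-2-en-1-yl)-6-[(1Z)-prop-1-en-1-yl]-1,3-dioxane-4-carboxylate | C=CC[C@]1(C(=O)OC(C)(C)C)C[C@H](/C=C\C)OC(C)(C)O1
F5 | step 5 | tert-butyl (2R,4R,5Z)-2,4-dihydroxy-2-(prop-2-en-1-yl)hept-5-enoate | C=CC[C@](O)(C(=O)OC(C)(C)C)C[C@@H](O)/C=C\C
F6 | step 9 | (1S,3R,4R,5R)-4,5-bis({(2E)-3-[4-(benzyloxy)phenyl]prop-2-enoyl}oxy)-1,3-dihydroxycyclohexane-1-carboxylic acid | O=C(/C=C/c1ccc(OCc2ccccc2)cc1)O[C@@H]1[C@H](O)C[C@@](O)(C(=O)O)C[C@H]1OC(=O)/C=C/c1ccc(OCc2ccccc2)cc1
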